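The δ-lactone (C10–C20–O–C7–C8–C9) is closed last, at C7–C8. C8 is the α-carbon shared by the C7 lactone carbonyl and the C15 ketone and sits on the cis fusion of the lactone with ring C, next to spiro centre C10. Hence a C15 methyl ketone enolate on a cyclohexene ring C attacks a carbonylimidazole hung on O20: one operation makes the β-keto lactone and the quaternary stereocentre C8, the tether enforcing its configuration. The precursor comes from a temporary spirolactone whose carbonyl is C15 (trivalent-titanium epoxide–acrylate coupling, Diels–Alder, MeLi opening). Ring D follows by Saegusa–Ito cyclization; a phenyl group is the latent C6 carboxyl.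

Key step: step 11

Remark: atom labels follow ent-kaurane numbering (ring A: C1–C5 and C10; C6 carboxyl carbon; C7 lactone carbonyl; ring C: C8, C9, C11–C14; ring D: C8, C13–C16; C17 methyl on C16; C20 the OCH2 carbon). The target is read as the 6,7-seco-ent-kaurane 7,20-lactone with 1α-OAc (cis to C20), C15 ketone and (16R)-methyl.

Assumption: the rhodium/(R)-binap catalyst is taken to deliver phenyl to the enone face that gives (S)-configured C5, by analogy with cyclohex-2-enone; if the sense is opposite, (S)-binap is used.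

Step 1
Reactants: 1 4,4-dimethylcyclohex-2-en-1-one; 2 phenylzinc bromide
Product: 3 trimethyl{[(3S)-4,4-dimethyl-3-phenylcyclohex-1-en-1-yl]oxy}silane
Conditions: [RhCl(C2H4)2]2 (1.5 mol %), (R)-binap (3.3 mol %), Me3SiCl, THF, 20 °C; non-aqueous work-up
Reagents that add atoms: chlorotrimethylsilane C[Si](C)(C)Cl
Why: Rhodium/binap-catalysed asymmetric conjugate arylation with an arylzinc sets C5 by catalyst control, the silyl chloride traps the enolate regiospecifically towards C10, and the phenyl ring is carried as the latent C6 carboxyl.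

Step 2
Reactants: 3 silyl enol ether
Product: 6 (3S)-4,4-dimethyl-2-methylidene-3-phenylcyclohexan-1-one, via Mannich base 4 (not isolated), via ammonium iodide 5 (not isolated)
Conditions: Me2N=CH2 I (Eschenmoser's salt), CH2Cl2, rt; MeI; aq. NaHCO3, rt
Reagents that add atoms: dimethyl(methylidene)ammonium iodide C[N+](C)=C.[I-]
Why: Mannich alkylation of the silyl enol ether at C10, quaternisation and E1cB loss of trimethylamine install the exocyclic C10=C20 alkene, so the C10 configuration of the intermediates does not matter.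

Step 3
Reactants: 6 methylidene ketone
Product: 7 (1S,3S)-4,4-dimethyl-2-methylidene-3-phenylcyclohexan-1-ol
Conditions: NaBH4, CeCl3·7H2O, MeOH, −78 → 0 °C
Reagents that add atoms: none
Why: Luche 1,2-reduction in which hydride should add to C1 so that the hydroxyl ends cis to the C5 phenyl (axial attack on the chair with equatorial phenyl), giving the cis-1,3 pattern of the target.

Step 4
Reactants: 7 allylic alcohol
Product: 8 (1S,3S)-1-(benzyloxy)-4,4-dimethyl-2-methylidene-3-phenylcyclohexane
Conditions: NaH, BnBr, Bu4NI (cat.), THF, 0 °C → rt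
Reagents that add atoms: benzyl bromide BrCc1ccccc1
Why: Williamson etherification gives a C1 ether that tolerates the later base, Lewis-acid and organometallic steps and is cleaved in the final hydrogenation.

Step 5
Reactants: 8 benzyl ether
Product: 9 (4S,8S)-4-(benzyloxy)-7,7-dimethyl-8-phenyl-1-oxaspiro[2.5]octane (both epimers at the spiro carbon)
Conditions: mCPBA, NaHCO3, CH2Cl2, 0 °C
Reagents that add atoms: 3-chloroperbenzoic acid OOC(=O)c1cccc(Cl)c1
Why: Prilezhaev epoxidation of the 1,1-disubstituted alkene, whose facial outcome is irrelevant because C10 becomes a planar radical in the next step.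

Step 6
Reactants: 9 spiro-epoxide; 10 2,2,2-trifluoroethyl prop-2-enoate
Product: 12 (6S,7S,11S)-7-(benzyloxy)-10,10-dimethyl-11-phenyl-2-oxaspiro[5.5]undecan-3-one, via hydroxy ester 11 (not isolated)
Conditions: Cp2TiCl2 (20 mol %), Zn, 2,4,6-collidine·HCl, THF, rt
Reagents that add atoms: none
Why: Trivalent titanium (Cp2TiCl formed in the flask) opens the epoxide to the tertiary C10 radical, which should add to the acrylate (Giese addition) anti to the axial C4 methyl and trans to both the C1 benzyloxy and C5 phenyl groups, and the C20 hydroxyl then lactonises on the activated ester to give the temporary lactone whose carbonyl is C15.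

Step 7
Reactants: 12 spirolactone
Product: 14 (6S,7S,11S)-7-(benzyloxy)-10,10-dimethyl-11-phenyl-2-oxaspiro[5.5]undec-4-en-3-one, via selenide 13 (not isolated)
Conditions: LiN(iPr)2, THF, −78 °C; PhSeBr; then H2O2, pyridine, CH2Cl2, 0 °C → rt
Reagents that add atoms: none
Why: α-Selenenylation of the lactone enolate and selenoxide syn-elimination, which can only go towards C9, give the C8=C9 dienophile.

Step 8
Reactants: 14 unsaturated spirolactone; 15 buta-1,3-diene
Product: 16 cis-fused lactone 2'-(benzyloxy)-5',5'-dimethyl-6'-phenyl-4a,5,8,8a-tetrahydrospiro[isochromane-4,1'-cyclohexan]-1-one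
Conditions: EtAlCl2 (0.3 equiv), butadiene (excess), toluene, −20 → 60 °C, sealed tube
Reagents that add atoms: none
Why: Lewis-acid-promoted Diels–Alder reaction builds ring C with the C12=C13 alkene, the diene being expected on the face of C9 flanked by the C1 ether oxygen and not by the bulkier C5 phenyl, which fixes C9 on a rigid ring while C8 is set cis and re-set in step 11.

Step 9
Reactants: 16 Diels–Alder lactone
Product: 17 1-{6-[2-(benzyloxy)-1-(hydroxymethyl)-5,5-dimethyl-6-phenylcyclohexyl]cyclohex-3-en-1-yl}ethan-1-one (in equilibrium with its cyclic hemiketal)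
Conditions: MeLi (1.05 equiv), THF, −78 °C; aq. NH4Cl
Reagents that add atoms: methyllithium [Li]C
Why: Single addition of methyllithium to the δ-lactone should stop at the lithium hemiketal at low temperature, and work-up opens it to the C15 methyl ketone and the free C20 hydroxyl, removing the temporary lactone.

Step 10
Reactants: 17 hydroxy ketone
Product: 18 imidazole-1-carboxylate of 17 at O20
Conditions: 1,1'-carbonyldiimidazole, CH2Cl2, rt
Reagents that add atoms: 1,1'-carbonyldiimidazole O=C(n1ccnc1)n1ccnc1
Why: O-Acylation of the primary alcohol, drawn from the hydroxy ketone–hemiketal equilibrium, places C7 on O20 as an activated carbonyl.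

Step 11
Reactants: 18 imidazole carboxylate
Product: 19 8a-acetyl-2'-(benzyloxy)-5',5'-dimethyl-6'-phenyl-4a,5,8,8a-tetrahydrospiro[isochromane-4,1'-cyclohexan]-1-one (C7 cis and acetyl trans to C10 on ring C)
Conditions: KN(SiMe3)2 (1.1 equiv), THF (0.01 M), −78 → 23 °C; aq. NH4Cl
Reagents that add atoms: none
Why: Deprotonation should give the methyl-side enolate first, but proton exchange through HN(SiMe3)2 interconverts it with the tetrasubstituted C8=C15 enolate, and only the latter reaches the carbonylimidazole through a six-membered transition state, so C8 attacks C7 and expels imidazolide (Curtin–Hammett control). The closest known reaction type is the Dieckmann/Claisen C-acylation of a ketone enolate by a carbonate or acyl imidazole to give a β-keto lactone. The lactone ring closes in the 6-(enolexo)-exo-trig mode. The new quaternary stereocentre C8 is controlled by the tether: allylic 1,3-strain in the exocyclic enolate places the C9–C10 bond axial on ring C, so C7 is delivered to the face of C8 syn to C10, which gives the cis ring fusion with the acetyl group (C15) trans to C10. The step needs C- over O-acylation and C8 over C16 selectivity; both rest on ring size (six against eight) and on the irreversibility of the closure, since the product has no hydrogen at C8 and imidazolide is too weak a nucleophile for retro-Claisen cleavage.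

Step 12
Reactants: 19 β-keto lactone
Product: 21 tetracyclic keto lactone with ring D closed (C16–C13) and a C11=C12 alkene, via silyl enol ether 20 (not isolated)
Conditions: Me3SiOTf, Et3N, CH2Cl2, 0 °C; then Pd(OAc)2 (1.1 equiv), MeCN, rt
Reagents that add atoms: none
Why: The only possible silyl enol ether (C15=C16) is turned by divalent palladium into a C16-bound palladium enolate that inserts the C12=C13 alkene in the 5-exo mode (Saegusa–Ito cyclization of a 2-silyloxy-1,5-diene), forming C16–C13 on the face of the axial acyl group as the bridge demands, and syn β-hydride elimination towards C11 leaves the C11=C12 alkene.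

Step 13
Reactants: 21 tetracyclic ketone
Product: 23 16-methylidene-15-ketone (exocyclic enone) with C11=C12 alkene, via Mannich base 22 (not isolated)
Conditions: CH2(NMe2)2, Ac2O, DMF, 95 °C
Reagents that add atoms: bis(dimethylamino)methane CN(C)CN(C)C
Why: Mannich reaction at C16, the only enolisable position, with the iminium acetate formed in the flask, followed by thermal loss of dimethylamine, gives the 16-en-15-one.

Step 14
Reactants: 23 enone
Product: 24 (16R)-1-hydroxy-16-methyl-15-oxo lactone carrying phenyl at C5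
Conditions: H2 (1 atm), Pd/C, EtOAc–EtOH, rt
Reagents that add atoms: none
Why: Heterogeneous hydrogenation saturates C11=C12 and C16=C17 and cleaves the benzyl ether, and hydrogen should reach C16 from the open exo face of ring D (away from the C9–C11–C12 bridge), leaving the C17 methyl endo as in the target.

Step 15
Reactants: 24 alcohol
Product: 25 1-acetate of 24
Conditions: Ac2O, pyridine, DMAP (cat.), CH2Cl2, rt
Reagents that add atoms: acetic anhydride CC(=O)OC(C)=O
Why: Standard acylation of the secondary C1 alcohol under conditions too mild to epimerise C16.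

Step 16
Reactants: 25 acetate
Product: 26 (16R)-1α-acetoxy-15-oxo-6,7-seco-ent-kauran-7,20-olid-6-oic acid (CNP0161834.1)
Conditions: RuCl3·xH2O (5 mol %), NaIO4 (excess), CCl4–MeCN–H2O, rt
Reagents that add atoms: sodium periodate [Na+].[O-]I(=O)(=O)=O; water O
Why: Catalytic RuO4, formed from RuCl3 and NaIO4, degrades the phenyl ring to the carboxylic acid while ketone, lactone and acetate are inert, so C5 keeps its configuration and C6 appears at the acid level.

Compound list

1 | 4,4-dimethylcyclohex-2-en-1-one | O=C1C=CC(C)(C)CC1 | starting material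
2 | phenylzinc bromide | Br[Zn]c1ccccc1 | starting material
3 | trimethyl{[(3S)-4,4-dimethyl-3-phenylcyclohex-1-en-1-yl]oxy}silane | C[Si](C)(C)OC1=C[C@H](c2ccccc2)C(C)(C)CC1 | intermediate
4 | trans-2-[(dimethylamino)methyl]-4,4-dimethyl-3-phenylcyclohexan-1-one (3S) | O=C1CCC(C)(C)[C@@H](c2ccccc2)[C@@H]1CN(C)C | intermediate
5 | N-methyl ammonium iodide of 4 | O=C1CCC(C)(C)[C@@H](c2ccccc2)[C@@H]1C[N+](C)(C)C.[I-] | intermediate
6 | (3S)-4,4-dimethyl-2-methylidene-3-phenylcyclohexan-1-one | O=C1CCC(C)(C)[C@@H](c2ccccc2)C1=C | intermediate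
7 | (1S,3S)-4,4-dimethyl-2-methylidene-3-phenylcyclohexan-1-ol (OH cis to Ph) | O[C@H]1CCC(C)(C)[C@@H](c2ccccc2)C1=C | intermediate
8 | (1S,3S)-1-(benzyloxy)-4,4-dimethyl-2-methylidene-3-phenylcyclohexane | C(c1ccccc1)O[C@H]1CCC(C)(C)[C@@H](c2ccccc2)C1=C | intermediate
9 | (4S,8S)-4-(benzyloxy)-7,7-dimethyl-8-phenyl-1-oxaspiro[2.5]octane, both epimers at the spiro carbon | C(c1ccccc1)O[C@H]1CCC(C)(C)[C@@H](c2ccccc2)C12CO2 | intermediate
10 | 2,2,2-trifluoroethyl prop-2-enoate | C=CC(=O)OCC(F)(F)F | starting material
11 | 2,2,2-trifluoroethyl 3-[2-(benzyloxy)-1-(hydroxymethyl)-5,5-dimethyl-6-phenylcyclohexyl]propanoate (chain on C10 trans to OBn and to Ph) | C(c1ccccc1)O[C@H]1CCC(C)(C)[C@@H](c2ccccc2)[C@]1(CO)CCC(=O)OCC(F)(F)F | intermediate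
12 | (6S,7S,11S)-7-(benzyloxy)-10,10-dimethyl-11-phenyl-2-oxaspiro[5.5]undecan-3-one (temporary lactone, carbonyl = C15) | C(c1ccccc1)O[C@H]1CCC(C)(C)[C@@H](c2ccccc2)[C@@]12COC(=O)CC2 | intermediate
13 | 4-(phenylselanyl) derivative of 12, both epimers at C8 | C(c1ccccc1)O[C@H]1CCC(C)(C)[C@@H](c2ccccc2)[C@@]12COC(=O)C([Se]c3ccccc3)C2 | intermediate
14 | (6S,7S,11S)-7-(benzyloxy)-10,10-dimethyl-11-phenyl-2-oxaspiro[5.5]undec-4-en-3-one | C(c1ccccc1)O[C@H]1CCC(C)(C)[C@@H](c2ccccc2)[C@@]12COC(=O)C=C2 | intermediate
15 | buta-1,3-diene | C=CC=C | starting material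
16 | cis-fused lactone 2'-(benzyloxy)-5',5'-dimethyl-6'-phenyl-4a,5,8,8a-tetrahydrospiro[isochromane-4,1'-cyclohexan]-1-one (H8 cis to H9; C11 on the C1 face of the lactone ring) | C(c1ccccc1)O[C@H]1CCC(C)(C)[C@@H](c2ccccc2)[C@@]12COC(=O)[C@H]1CC=CC[C@H]12 | intermediate
17 | 1-{6-[2-(benzyloxy)-1-(hydroxymethyl)-5,5-dimethyl-6-phenylcyclohexyl]cyclohex-3-en-1-yl}ethan-1-one (acetyl at C8 cis to C10) | C(c1ccccc1)O[C@H]1CCC(C)(C)[C@@H](c2ccccc2)[C@]1(CO)[C@@H]1CC=CC[C@@H]1C(C)=O | intermediate
18 | imidazole-1-carboxylate of 17 at O20 | C(c1ccccc1)O[C@H]1CCC(C)(C)[C@@H](c2ccccc2)[C@]1(COC(=O)n3ccnc3)[C@@H]1CC=CC[C@@H]1C(C)=O | intermediate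
19 | 8a-acetyl-2'-(benzyloxy)-5',5'-dimethyl-6'-phenyl-4a,5,8,8a-tetrahydrospiro[isochromane-4,1'-cyclohexan]-1-one (C7 cis, acetyl trans to C10 on ring C) | C(c1ccccc1)O[C@H]1CCC(C)(C)[C@@H](c2ccccc2)[C@@]12COC(=O)[C@@]1(C(C)=O)CC=CC[C@H]12 | intermediate
20 | trimethylsilyl enol ether of 19 (C15(OSiMe3)=C16H2) | C(c1ccccc1)O[C@H]1CCC(C)(C)[C@@H](c2ccccc2)[C@@]12COC(=O)[C@@]1(C(=C)O[Si](C)(C)C)CC=CC[C@H]12 | intermediate
21 | tetracyclic 15-keto 7,20-lactone with ring D closed, C16H2, C11=C12 alkene, 1-OBn, 5-phenyl | C(c1ccccc1)O[C@H]1CCC(C)(C)[C@@H](c2ccccc2)[C@@]12COC(=O)[C@@]13C[C@@H](C=C[C@H]12)CC3=O | intermediate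
22 | 16-[(dimethylamino)methyl] derivative of 21, both epimers at C16 | C(c1ccccc1)O[C@H]1CCC(C)(C)[C@@H](c2ccccc2)[C@@]12COC(=O)[C@@]13C[C@@H](C=C[C@H]12)C(CN(C)C)C3=O | intermediate
23 | 16-methylidene derivative of 21 (16-en-15-one) | C(c1ccccc1)O[C@H]1CCC(C)(C)[C@@H](c2ccccc2)[C@@]12COC(=O)[C@@]13C[C@@H](C=C[C@H]12)C(=C)C3=O | intermediate
24 | (16R)-1α-hydroxy-16-methyl-15-oxo-5-phenyl 7,20-lactone (saturated rings C and D) | O[C@H]1CCC(C)(C)[C@@H](c2ccccc2)[C@@]12COC(=O)[C@@]13C[C@@H](CC[C@H]12)[C@@H](C)C3=O | intermediate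
25 | 1-acetate of 24 | CC(=O)O[C@H]1CCC(C)(C)[C@@H](c2ccccc2)[C@@]12COC(=O)[C@@]13C[C@@H](CC[C@H]12)[C@@H](C)C3=O | intermediate
26 | (16R)-1α-acetoxy-15-oxo-6,7-seco-ent-kauran-7,20-olid-6-oic acid (CNP0161834.1) | CC(=O)O[C@H]1CCC(C)(C)[C@@H](C(=O)O)[C@@]12COC(=O)[C@@]13C[C@@H](CC[C@H]12)[C@@H](C)C3=O | target

Total step count: 16. Longest linear sequence: 16 steps (1 to 26).

Steps most likely to fail: 11, 8 and 12.

Step 11. The process at risk is enolate regiocontrol: the methyl-side enolate may be consumed by intermolecular acylation or O-acylation before it equilibrates to the C8 enolate. The fallback makes C8 the only acidic position. It sets out from 16: Me2AlSEt (from AlMe3 and ethanethiol) opens the lactone to the hydroxy S-ethyl thioester F1, which is used at once; 1,1'-carbonyldiimidazole gives the imidazole carboxylate F2; LiN(SiMe3)2 at −78 °C forms the thioester enolate and closes the lactone at C7–C8 to the thioester lactone F3; Me2CuLi (or MeZnI with PdCl2(PPh3)2, Fukuyama coupling) converts the thioester into the methyl ketone and comes back to the route at 19.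

Step 8. The processes at risk are low dienophile reactivity at the neopentyl β-carbon, so that diene polymerisation outruns cycloaddition, and loss of facial selectivity. The fallback builds ring C stepwise and sets out from 14: Hosomi–Sakurai conjugate allylation (allyltrimethylsilane, TiCl4, −78 °C) gives the C9-allyl lactone F4; enolate allylation (LiN(iPr)2, allyl bromide) gives the trans-diallyl lactone F5; ring-closing metathesis with second-generation Grubbs catalyst gives the trans-fused cyclohexene lactone F6, the C8 epimer of 16. Because C8 is planarised in step 11, F6 is taken through the conditions of steps 9 and 10 to the hydroxy ketone F7 and the imidazole carboxylate F8, and step 11 then comes back to the route at 19.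

Step 12. The processes at risk are protodesilylation to the ketone without C–C bond formation and palladium hydride chain-walking that moves the ring C alkene to C9. The fallback closes ring D by an enyne cyclisation and sets out from 16: lithium (trimethylsilyl)acetylide opens the lactone to the hydroxy ynone F9; 4-nitrophenyl chloroformate and pyridine give the carbonate F10; LiN(SiMe3)2 at −78 °C closes the lactone at C7–C8 through the only enolisable position to the silyl ynone lactone F11; Bu4NF buffered with AcOH gives the terminal ynone F12; palladium-hydride reductive 1,6-enyne cyclisation (Pd2(dba)3, AcOH, Et3SiH) forms C16–C13 and gives the exocyclic enone with saturated ring C F13; hydrogenation under the conditions of step 14 comes back to the route at 24.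

Further compounds

F1 | step 11 | hydroxy S-ethyl thioester from 16 (C15 thioester on C8, free C20 hydroxyl) | C(c1ccccc1)O[C@H]1CCC(C)(C)[C@@H](c2ccccc2)[C@]1(CO)[C@@H]1CC=CC[C@@H]1C(=O)SCC
F2 | step 11 | imidazole-1-carboxylate of F1 at O20 | C(c1ccccc1)O[C@H]1CCC(C)(C)[C@@H](c2ccccc2)[C@]1(COC(=O)n3ccnc3)[C@@H]1CC=CC[C@@H]1C(=O)SCC
F3 | step 11 | 7,20-lactone with S-ethyl thioester (C15) on quaternary C8 | C(c1ccccc1)O[C@H]1CCC(C)(C)[C@@H](c2ccccc2)[C@@]12COC(=O)[C@@]1(C(=O)SCC)CC=CC[C@H]12
F4 | step 8 | C9-allyl spirolactone | C(c1ccccc1)O[C@H]1CCC(C)(C)[C@@H](c2ccccc2)[C@@]12COC(=O)C[C@H]2CC=C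
F5 | step 8 | trans-C8,C9-diallyl spirolactone | C(c1ccccc1)O[C@H]1CCC(C)(C)[C@@H](c2ccccc2)[C@@]12COC(=O)[C@H](CC=C)[C@H]2CC=C
F6 | step 8 | trans-fused cyclohexene lactone, C8 epimer of 16 | C(c1ccccc1)O[C@H]1CCC(C)(C)[C@@H](c2ccccc2)[C@@]12COC(=O)[C@@H]1CC=CC[C@H]12
F7 | step 8 | hydroxy ketone, C8 epimer of 17 | C(c1ccccc1)O[C@H]1CCC(C)(C)[C@@H](c2ccccc2)[C@]1(CO)[C@@H]1CC=CC[C@H]1C(C)=O
F8 | step 8 | imidazole-1-carboxylate, C8 epimer of 18 | C(c1ccccc1)O[C@H]1CCC(C)(C)[C@@H](c2ccccc2)[C@]1(COC(=O)n3ccnc3)[C@@H]1CC=CC[C@H]1C(C)=O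
F9 | step 12 | hydroxy (trimethylsilyl)ynone from 16 | C(c1ccccc1)O[C@H]1CCC(C)(C)[C@@H](c2ccccc2)[C@]1(CO)[C@@H]1CC=CC[C@@H]1C(=O)C#C[Si](C)(C)C
F10 | step 12 | 4-nitrophenyl carbonate of F9 at O20 | C(c1ccccc1)O[C@H]1CCC(C)(C)[C@@H](c2ccccc2)[C@]1(COC(=O)Oc3ccc(cc3)[N+](=O)[O-])[C@@H]1CC=CC[C@@H]1C(=O)C#C[Si](C)(C)C
F11 | step 12 | 7,20-lactone with (trimethylsilyl)propynoyl group on quaternary C8 | C(c1ccccc1)O[C@H]1CCC(C)(C)[C@@H](c2ccccc2)[C@@]12COC(=O)[C@@]1(C(=O)C#C[Si](C)(C)C)CC=CC[C@H]12
F12 | step 12 | terminal ynone from F11 | C(c1ccccc1)O[C@H]1CCC(C)(C)[C@@H](c2ccccc2)[C@@]12COC(=O)[C@@]1(C(=O)C#C)CC=CC[C@H]12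
F13 | step 12 | 16-methylidene-15-ketone with saturated ring C (11,12-dihydro-23) | C(c1ccccc1)O[C@H]1CCC(C)(C)[C@@H](c2ccccc2)[C@@]12COC(=O)[C@@]13C[C@@H](CC[C@H]12)C(=C)C3=O
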